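The seven-membered ring is disconnected at C6–C7 and C9–C10 (daucane numbering). The oxygen-bearing carbons C6 and C10 are 1,4-related across the C5–C1 ring-fusion bond and are spanned by the three-carbon unit C7–C8(C14)–C9. In one flask, 2-(chloromethyl)allyltrimethylsilane is joined to a trans-cyclopentane-1,2-dicarbaldehyde: indium-mediated allylation of the C6 aldehyde, steered by the free cis C4 hydroxyl, then aluminium-promoted allylsilane closure onto the neopentyl C10 aldehyde. This should give the trans-fused hydroazulene with both carbinols and a C8 exocyclic methylene. The precursor, a C1-methyl, C4-hydroxy, C4-isopropyl dialdehyde, comes from (S)-terpinen-4-ol by ozonolysis, aldol ring contraction, conjugate vinylation and a second ozonolysis.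

Key step: step 6

Remarks on the chemistry:
- Numbering: the bicyclic compounds carry daucane numbers (C1 ring-fusion carbon with the methyl group C15, C4 isopropyl carbinol, C5 ring-fusion CH, C6 acyloxy carbon, C8 alkene carbon with C14, C10 ketone); β is the face of the C1 methyl group.
- Assumption: (S)-terpinen-4-ol is used as a single enantiomer; the enantiomeric purity of the purchased lot is checked before use, because essential-oil material can be scalemic.
- Assumption: the C10 carbinol of 12 and 14 is drawn as the expected 10α (10R) epimer; the 10β epimer would give the same ketone in step 8.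
- The C4 silyl ether is removed before the annulation (step 4), so that the C4 hydroxyl can chelate and direct the first allylation.

Step 1
Reactants: 1 (S)-terpinen-4-ol
Product: 2 triethyl{[(1S)-4-methyl-1-(propan-2-yl)cyclohex-3-en-1-yl]oxy}silane
Conditions: TESOTf, 2,6-lutidine, CH2Cl2, 0 °C to rt
Reagents that add atoms: triethylsilyl trifluoromethanesulfonate, CC[Si](CC)(CC)OS(=O)(=O)C(F)(F)F
Why: Silyl triflate silylation of a hindered tertiary alcohol (silyl ether formation) is reliable, does not involve the C4 stereocenter, protects the carbinol through ozonolysis and condensation, and provides the steric director for step 3.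

Step 2
Reactants: 2 triethyl{[(1S)-4-methyl-1-(propan-2-yl)cyclohex-3-en-1-yl]oxy}silane
Product: 4 (5R)-2-methyl-5-(propan-2-yl)-5-[(triethylsilyl)oxy]cyclopent-1-ene-1-carbaldehyde, via keto aldehyde 3 (not isolated)
Conditions: O3, pyridine, CH2Cl2, −78 °C; then piperidine, AcOH, toluene, 60 °C
Reagents that add atoms: ozone, [O-][O+]=O
Why: Pyridine-mediated reductive ozonolysis cleaves the ring alkene straight to the 1,6-keto aldehyde, and piperidinium acetate then turns the aldehyde into its enamine, which attacks the methyl ketone and dehydrates (intramolecular aldol condensation closing the five-membered ring) to the 2-methylcyclopentenecarbaldehyde; no stereocenter is formed and C4 is untouched.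

Step 3
Reactants: 4 (5R)-2-methyl-5-(propan-2-yl)-5-[(triethylsilyl)oxy]cyclopent-1-ene-1-carbaldehyde; 5 vinylmagnesium bromide
Product: 7 (1R,2R,5R)-2-ethenyl-2-methyl-5-(propan-2-yl)-5-[(triethylsilyl)oxy]cyclopentane-1-carbaldehyde, via silyl enol ether 6 (not isolated)
Conditions: CuBr·SMe2 (10 mol%), TMSCl, HMPA, THF, −78 °C; then 1 M HCl, THF, 0 °C
Reagents that add atoms: vinylmagnesium bromide (5), C=C[Mg]Br
Why: Copper-catalysed, TMSCl-accelerated conjugate addition of the Grignard reagent (Nakamura–Kuwajima conditions) should build the quaternary C1 on the α-face, anti to the triethylsilyloxy group, whose silyl group sits over the β-face while the isopropyl group turns its methine hydrogen toward the ring; trapping as the silyl enol ether excludes β-elimination of the silyloxy group, and hydrolysis protonates C5 from the same open α-face, placing the formyl group β (trans to vinyl, cis to the silyl ether), which is also the less crowded epimer.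

Step 4
Reactants: 7 (1R,2R,5R)-2-ethenyl-2-methyl-5-(propan-2-yl)-5-[(triethylsilyl)oxy]cyclopentane-1-carbaldehyde
Product: 8 (1R,2R,5R)-2-ethenyl-5-hydroxy-2-methyl-5-(propan-2-yl)cyclopentane-1-carbaldehyde
Conditions: HF·pyridine, pyridine, THF, 0 °C to rt
Reagents that add atoms: none
Why: Buffered fluoride cleavage of the tertiary silyl ether (desilylation) frees the C4 hydroxyl without enolising the aldehyde, so the β-hydroxy aldehyde never meets the basic conditions that cause retro-aldol or elimination; no stereocenter changes.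

Step 5
Reactants: 8 (1R,2R,5R)-2-ethenyl-5-hydroxy-2-methyl-5-(propan-2-yl)cyclopentane-1-carbaldehyde
Product: 9 (1S,2R,3R)-3-hydroxy-1-methyl-3-(propan-2-yl)cyclopentane-1,2-dicarbaldehyde
Conditions: O3, pyridine, CH2Cl2, −78 °C
Reagents that add atoms: ozone, [O-][O+]=O
Why: Pyridine-mediated reductive ozonolysis of the vinyl group on the quaternary carbon should give the C10 aldehyde without a basic or peroxide-reduction stage, so C5 is not epimerised, and C10, being trans to both the C6 formyl group and the C4 hydroxyl, cannot form a lactol; no new stereocenter, and 9 is used at once.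

Step 6
Reactants: 9 (1S,2R,3R)-3-hydroxy-1-methyl-3-(propan-2-yl)cyclopentane-1,2-dicarbaldehyde; 10 2-(chloromethyl)allyltrimethylsilane
Product: 12 (3R,3aS,4S,8R,8aS)-8a-methyl-6-methylidene-3-(propan-2-yl)decahydroazulene-3,4,8-triol (dauc-8(14)-ene-4β,6α,10α-triol), via homoallylic alcohol 11 (not isolated)
Conditions: In powder, NaI (cat.), THF, 0 °C to rt; then THF removed, CH2Cl2, EtAlCl2, −78 to −20 °C
Reagents that add atoms: 2-(chloromethyl)allyltrimethylsilane (10), C=C(CCl)C[Si](C)(C)C
Why: Indium inserts into the allylic C–Cl bond and the allylindium species adds through its far terminus (SE2', cyclic six-membered transition state) to the C6 aldehyde to form C6–C7; EtAlCl2 then converts the hydroxyl groups into aluminium alkoxides with loss of ethane and activates the C10 aldehyde, which the allylsilane terminus attacks to form C9–C10, the β-silyl cation at C8 losing silicon to leave the exocyclic methylene. The closest known reaction type is the [3+4] annulation of 1,4-dicarbonyl compounds with 2-(halomethyl)allylsilanes, a Barbier allylation followed by an intramolecular Hosomi–Sakurai reaction. The seven-membered ring closes with the allylsilane C8=C9 bond inside the new ring and the C10=O bond outside it (7-endo with respect to the alkene, exo-trig with respect to the carbonyl), and the trans ring fusion is already fixed in the dialdehyde. C6 is controlled by chelation of indium between the cis C4 hydroxyl and the C6 carbonyl oxygen (Cram chelate model for a β-hydroxy aldehyde), the allyl group entering on the chelate face turned away from C1 and its methyl group to give the 6α (6S) carbinol; C10 is expected 10α through the aluminium alkoxide on O6, but its configuration is erased in step 8. The step needs a single allylation, at C6: only the C6 aldehyde can chelate (the neopentyl C10 aldehyde is trans to the C4 hydroxyl) and one equivalent of 10 is used, the trans carbonyl groups cannot form the bridged lactols that divert cis-1,4-dicarbonyl compounds, and the alkylaluminium removes the protons that could protodesilylate the allylsilane.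

Step 7
Reactants: 12 (3R,3aS,4S,8R,8aS)-8a-methyl-6-methylidene-3-(propan-2-yl)decahydroazulene-3,4,8-triol; 13 4-acetoxybenzoic acid
Product: 14 [(3R,3aS,4S,8R,8aS)-3,8-dihydroxy-8a-methyl-6-methylidene-3-(propan-2-yl)decahydroazulen-4-yl] 4-(acetyloxy)benzoate
Conditions: DCC, DMAP (cat.), CH2Cl2, 0 °C to rt
Reagents that add atoms: 4-acetoxybenzoic acid (13), CC(=O)Oc1ccc(cc1)C(=O)O
Why: Steglich esterification with one equivalent of acid should acylate the C6 hydroxyl (next to the tertiary C5–H and hydrogen-bonded to the C4 hydroxyl) in preference to the neopentyl C10 hydroxyl beside the quaternary C1, while the tertiary C4 hydroxyl is inert; no stereocenter is affected.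

Step 8
Reactants: 14 [(3R,3aS,4S,8R,8aS)-3,8-dihydroxy-8a-methyl-6-methylidene-3-(propan-2-yl)decahydroazulen-4-yl] 4-(acetyloxy)benzoate
Product: 16 [(3R,3aS,4S,8aS)-3-hydroxy-6,8a-dimethyl-8-oxo-3-(propan-2-yl)-1,2,3,3a,4,5,8,8a-octahydroazulen-4-yl] 4-(acetyloxy)benzoate, via exo-methylene ketone 15 (not isolated)
Conditions: Dess–Martin periodinane, NaHCO3, CH2Cl2, rt; then DBU (0.2 equiv), 0 °C
Reagents that add atoms: none
Why: Dess–Martin oxidation turns the remaining secondary alcohol into the C10 ketone and erases its configuration, and catalytic amidine base then removes the doubly activated C9 proton and reprotonates the dienolate at the exocyclic carbon (base-mediated alkene isomerisation) to give the only conjugated isomer, C8=C9; brief exposure at 0 °C avoids deprotonation at C7 and loss of the C6 ester.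

Step 9
Reactants: 16 [(3R,3aS,4S,8aS)-3-hydroxy-6,8a-dimethyl-8-oxo-3-(propan-2-yl)-1,2,3,3a,4,5,8,8a-octahydroazulen-4-yl] 4-(acetyloxy)benzoate
Product: 17 [(3R,3aS,4S,8aS)-3-hydroxy-6,8a-dimethyl-8-oxo-3-(propan-2-yl)-1,2,3,3a,4,5,8,8a-octahydroazulen-4-yl] 4-hydroxybenzoate (CNP0210039.1)
Conditions: NH4OAc, MeOH/H2O, rt
Reagents that add atoms: none
Why: Chemoselective deacetylation: a phenolic acetate is cleaved by neutral ammonium acetate in aqueous methanol far faster than the hindered secondary benzoate, and the base-sensitive 6-acyloxy enone never meets alkoxide; no stereocenter is touched.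

Compound list
1 | (S)-terpinen-4-ol, (1S)-4-methyl-1-(propan-2-yl)cyclohex-3-en-1-ol | CC1=CC[C@](O)(C(C)C)CC1 | starting material
2 | triethyl{[(1S)-4-methyl-1-(propan-2-yl)cyclohex-3-en-1-yl]oxy}silane | CC1=CC[C@](O[Si](CC)(CC)CC)(C(C)C)CC1 | intermediate
3 | (3S)-6-oxo-3-(propan-2-yl)-3-[(triethylsilyl)oxy]heptanal | O=CC[C@](O[Si](CC)(CC)CC)(C(C)C)CCC(C)=O | intermediate (not isolated)
4 | (5R)-2-methyl-5-(propan-2-yl)-5-[(triethylsilyl)oxy]cyclopent-1-ene-1-carbaldehyde | O=CC1=C(C)CC[C@@]1(O[Si](CC)(CC)CC)C(C)C | intermediate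
5 | vinylmagnesium bromide | C=C[Mg]Br | starting material
6 | trimethylsilyl enol ether of 7 (E/Z mixture at the enol ether) | C=C[C@@]1(C)CC[C@@](O[Si](CC)(CC)CC)(C(C)C)C1=CO[Si](C)(C)C | intermediate (not isolated)
7 | (1R,2R,5R)-2-ethenyl-2-methyl-5-(propan-2-yl)-5-[(triethylsilyl)oxy]cyclopentane-1-carbaldehyde | C=C[C@@]1(C)CC[C@@](O[Si](CC)(CC)CC)(C(C)C)[C@@H]1C=O | intermediate
8 | (1R,2R,5R)-2-ethenyl-5-hydroxy-2-methyl-5-(propan-2-yl)cyclopentane-1-carbaldehyde | C=C[C@@]1(C)CC[C@@](O)(C(C)C)[C@@H]1C=O | intermediate
9 | (1S,2R,3R)-3-hydroxy-1-methyl-3-(propan-2-yl)cyclopentane-1,2-dicarbaldehyde | O=C[C@@]1(C)CC[C@@](O)(C(C)C)[C@@H]1C=O | intermediate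
10 | 2-(chloromethyl)allyltrimethylsilane | C=C(CCl)C[Si](C)(C)C | starting material
11 | (1S,2S,3R)-3-hydroxy-2-[(1S)-1-hydroxy-3-[(trimethylsilyl)methyl]but-3-en-1-yl]-1-methyl-3-(propan-2-yl)cyclopentane-1-carbaldehyde | O=C[C@@]1(C)CC[C@@](O)(C(C)C)[C@@H]1[C@@H](O)CC(=C)C[Si](C)(C)C | intermediate (not isolated)
12 | (3R,3aS,4S,8R,8aS)-8a-methyl-6-methylidene-3-(propan-2-yl)decahydroazulene-3,4,8-triol | C=C1C[C@@H](O)[C@@]2(C)CC[C@@](O)(C(C)C)[C@@H]2[C@@H](O)C1 | intermediate
13 | 4-acetoxybenzoic acid | CC(=O)Oc1ccc(cc1)C(=O)O | starting material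
14 | [(3R,3aS,4S,8R,8aS)-3,8-dihydroxy-8a-methyl-6-methylidene-3-(propan-2-yl)decahydroazulen-4-yl] 4-(acetyloxy)benzoate | C=C1C[C@@H](O)[C@@]2(C)CC[C@@](O)(C(C)C)[C@@H]2[C@@H](OC(=O)c2ccc(OC(C)=O)cc2)C1 | intermediate
15 | [(3R,3aS,4S,8aS)-3-hydroxy-8a-methyl-6-methylidene-8-oxo-3-(propan-2-yl)decahydroazulen-4-yl] 4-(acetyloxy)benzoate | C=C1CC(=O)[C@@]2(C)CC[C@@](O)(C(C)C)[C@@H]2[C@@H](OC(=O)c2ccc(OC(C)=O)cc2)C1 | intermediate (not isolated)
16 | [(3R,3aS,4S,8aS)-3-hydroxy-6,8a-dimethyl-8-oxo-3-(propan-2-yl)-1,2,3,3a,4,5,8,8a-octahydroazulen-4-yl] 4-(acetyloxy)benzoate | CC1=CC(=O)[C@@]2(C)CC[C@@](O)(C(C)C)[C@@H]2[C@@H](OC(=O)c2ccc(OC(C)=O)cc2)C1 | intermediate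
17 | [(3R,3aS,4S,8aS)-3-hydroxy-6,8a-dimethyl-8-oxo-3-(propan-2-yl)-1,2,3,3a,4,5,8,8a-octahydroazulen-4-yl] 4-hydroxybenzoate | CC1=CC(=O)[C@@]2(C)CC[C@@](O)(C(C)C)[C@@H]2[C@@H](OC(=O)c2ccc(O)cc2)C1 | target

Total step count: 9. Longest linear sequence: 9 steps (1 to 17); compounds 5, 10 and 13 are purchased.

Steps most likely to fail

Step 6. The first allylation may not stop at one aldehyde or may start at C10, the allylsilane may be protodesilylated before it cyclises, or the seven-membered closure onto the neopentyl aldehyde may be too slow. The fallback closes the ring by olefin metathesis instead and sets out from 9. Indium-mediated, chelation-controlled allylation with 3-bromo-2-methylpropene in THF/H2O should give the C6 methallyl carbinol aldehyde F1. Excess vinylmagnesium bromide 5 in THF at −78 °C then adds to the C10 aldehyde to give the triol diene F2. Ring-closing metathesis with the second-generation Grubbs catalyst (H2IMes)(PCy3)Cl2Ru=CHPh in CH2Cl2 at 40 °C forms C8=C9 directly and gives the dauc-8-ene-4β,6α,10-triol F3. MnO2 oxidises only the allylic C10 alcohol, giving the 4β,6α-dihydroxy enone F4, and Steglich esterification of its single secondary hydroxyl with 13 returns to the route at 16.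

Step 3. Facial selectivity of the conjugate addition may be poor (attack syn to the silyloxy group, giving the C1 epimer), or 1,2-addition may compete. The fallback replaces the steric director by a larger, more rigid one and sets out from 1. TBSOTf and 2,6-lutidine give the tert-butyldimethylsilyl ether F5. Ozonolysis and aldol condensation as in step 2 pass through the keto aldehyde F6 to the enal F7. Conjugate vinylation with 5 as in step 3 passes through the trimethylsilyl enol ether F8 to the vinyl aldehyde F9, and aqueous HF in MeCN removes the silyl ether, returning to the route at 8.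

Step 7. Acylation may not discriminate between the C6 and C10 hydroxyls, or may go twice. The fallback masks the 4,6-diol before the oxidation and sets out from 12. 2,2-Dimethoxypropane with PPTS should give the 4,6-O-isopropylidene acetal F10, whose only free hydroxyl is at C10. Dess–Martin oxidation gives the exo-methylene ketone acetal F11. Aqueous HCl in THF cleaves the acetal and moves the alkene into conjugation, giving the dihydroxy enone F4, and Steglich esterification of its only secondary hydroxyl with 13 returns to the route at 16.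

Further compounds
F1 | step 6 | (1S,2S,3R)-3-hydroxy-2-[(1S)-1-hydroxy-3-methylbut-3-en-1-yl]-1-methyl-3-(propan-2-yl)cyclopentane-1-carbaldehyde | O=C[C@@]1(C)CC[C@@](O)(C(C)C)[C@@H]1[C@@H](O)CC(C)=C
F2 | step 6 | C10 vinyl carbinol of F1, triol diene (both C10 epimers) | C=CC(O)[C@@]1(C)CC[C@@](O)(C(C)C)[C@@H]1[C@@H](O)CC(C)=C
F3 | step 6 | dauc-8-ene-4β,6α,10-triol (both C10 epimers) | CC1=CC(O)[C@@]2(C)CC[C@@](O)(C(C)C)[C@@H]2[C@@H](O)C1
F4 | step 6 | 4β,6α-dihydroxydauc-8-en-10-one | CC1=CC(=O)[C@@]2(C)CC[C@@](O)(C(C)C)[C@@H]2[C@@H](O)C1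
F5 | step 3 | tert-butyldimethyl{[(1S)-4-methyl-1-(propan-2-yl)cyclohex-3-en-1-yl]oxy}silane | CC1=CC[C@](O[Si](C)(C)C(C)(C)C)(C(C)C)CC1
F6 | step 3 | (3S)-3-[(tert-butyldimethylsilyl)oxy]-6-oxo-3-(propan-2-yl)heptanal | O=CC[C@](O[Si](C)(C)C(C)(C)C)(C(C)C)CCC(C)=O
F7 | step 3 | (5R)-5-[(tert-butyldimethylsilyl)oxy]-2-methyl-5-(propan-2-yl)cyclopent-1-ene-1-carbaldehyde | O=CC1=C(C)CC[C@@]1(O[Si](C)(C)C(C)(C)C)C(C)C
F8 | step 3 | trimethylsilyl enol ether of F9 (E/Z mixture) | C=C[C@@]1(C)CC[C@@](O[Si](C)(C)C(C)(C)C)(C(C)C)C1=CO[Si](C)(C)C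
F9 | step 3 | (1R,2R,5R)-5-[(tert-butyldimethylsilyl)oxy]-2-ethenyl-2-methyl-5-(propan-2-yl)cyclopentane-1-carbaldehyde | C=C[C@@]1(C)CC[C@@](O[Si](C)(C)C(C)(C)C)(C(C)C)[C@@H]1C=O
F10 | step 7 | 4,6-O-isopropylidene acetal of 12 | C=C1C[C@@H](O)[C@@]2(C)CC[C@@](O3)(C(C)C)[C@@H]2[C@@H](OC3(C)C)C1
F11 | step 7 | 4,6-O-isopropylidene acetal of 4β,6α-dihydroxydauc-8(14)-en-10-one | C=C1CC(=O)[C@@]2(C)CC[C@@](O3)(C(C)C)[C@@H]2[C@@H](OC3(C)C)C1
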